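(The data stem from a simulated flask on assumed constants; noise was put on by code.)

Begin at early times and ask what a charge of free catalyst buys.

| setting | cedar | ash | maple | flask |
|---|---|---|---|---|
| substrate | 0.40 M | 0.40 M | 0.40 M | 0.40 M |
| coupling partner | 0.52 M | 0.52 M | 0.78 M | 0.520 M |
| free catalyst | 0.14 mM | 0.32 mM | 0.21 mM | 0.21 mM |
| remark | run made earlier | run made earlier | run made earlier |  |

| run | time / h | product / % | substrate / % |
|---|---|---|---|
| cedar | 2.50 | 3.4 | 95.9 |
| cedar | 5.00 | 7.0 | 93.5 |
| cedar | 8.00 | 9.7 | 90.4 |
| cedar | 10.0 | 11.7 | 88.7 |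
| cedar | 12.0 | 12.9 | 86.5 |
| cedar | 15.0 | 14.1 | 85.6 |
| ash | 1.00 | 3.0 | 96.4 |
| ash | 3.00 | 9.9 | 90.9 |
| ash | 5.00 | 15.0 | 85.2 |
| ash | 8.00 | 21.1 | 79.2 |
| ash | 12.0 | 26.3 | 73.2 |
| ash | 15.0 | 29.3 | 70.9 |
| maple | 1.33 | 3.5 | 95.9 |
| maple | 4.00 | 9.4 | 90.6 |
| maple | 8.00 | 17.2 | 82.5 |
| maple | 10.0 | 19.8 | 80.2 |
| maple | 15.0 | 25.1 | 74.4 |

(each reading ± 0.3 percentage points)

- factor on the rate of making product when 20% of the substrate are converted if coupling partner is charged twice over
- factor on the rate when 20% of the substrate are converted if free catalyst is charged at 2.0 mM instead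



Take the main step first. From cedar to ash, c(free catalyst) rises by a factor of 2.29 and the rate up to the first reading by 2.21. With this step alone in the reckoning, 2.0 mM therefore raises the rate by 9.52.

Now add one process: the rate falls as the hours pass. Call the fall of the logarithm of the rate per hour, from the first reading to the last interval, the fade constant, 0.0885 h⁻¹, the mean of cedar and ash. Ash ends at 29.3% product against 14.1% for cedar, yet cedar's fall reads 0.0926 h⁻¹ and ash's 0.0845 h⁻¹, so reckon the fade on the clock.

It enters as a correction, exp(fade × time). Scaled to the flask's catalyst, cedar and ash give 21.1% and 19.2% product at 15.0 h, so put 20% conversion near that time. At 2.0 mM the early rate reaches it in 1.07 h. The later arrival costs the flask a factor, and my ratio becomes 32.7.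

Then add the coupling partner. Maple, with 1.50 times the charge, has a slope over its last interval 1.64 times the slope scaled from the last intervals of cedar and ash, which are not the same hours. Taken as a power of the charge, that gives 2.33 on doubling.

The forecast gives 3 for doubling, higher than mine, and 33 for the catalyst, holding that “The decay follows clock time, not conversion”.

The flask gives 2.71 and 28.3, and reaches 20% conversion at 14.0 h.

    coupling partner + catalyst intermediate A ⇌ catalyst intermediate B (K = 107 L mol⁻¹, k = 267 L mol⁻¹ h⁻¹)
    substrate + free catalyst → catalyst intermediate A (k = 3600 L mol⁻¹ h⁻¹)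
    2 free catalyst ⇌ resting dimer, settled at all times (K = 2410 L mol⁻¹)
    catalyst intermediate B ⇌ released group + catalyst intermediate C (K = 0.280 M, k = 147 h⁻¹)
    coupling partner → decomposed reagent (k = 0.125 h⁻¹)
    catalyst intermediate C → free catalyst + product (k = 130 h⁻¹)

Put 14.0 h into the correction: the 2.0 mM factor becomes 30.0, against 28.3. One source of the fade is the step from coupling partner to decomposed reagent: at 15.0 h the flask holds 0.388 M of decomposed reagent and 9.58% of its coupling partner charge. Without that step, the rate at 20% conversion stands at 3.14 times the actual one, while exp(fade × 14.0 h) gives 3.45.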